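**Plan**

- Retrosynthetic cuts: first both C7=C8 and C7'=C8' double bonds (two-directional double Wittig of two identical C15 ring phosphonium salts onto the all-E C20 dialdehyde); then each side chain at its trisubstituted C=C (stabilised Wittig) and at the CH2 on the ring (one-carbon homologation of a ring carbaldehyde); last, in each ring, C3–C4 and C1–C2.
- Enabling feature: each end group is a cyclohexene whose only ring double bond, C5=C6, lies between C4 and C1. The ring is therefore the [4+2] adduct of the diene C4H2=C5(CH3)–C6(CH2OSi)=C1(CH3)2 and the two-carbon dienophile C3=C2 of acrolein; the gem-dimethyl carbon C1 is the fully substituted diene terminus and C2 is the only stereocentre.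
- Forward order: the silyloxymethyl diene is made in four steps; one amine-catalysed enantioselective Diels–Alder reaction closes the only ring that has to be built; the side chain is extended; C7–OH becomes the phosphonium salt; both halves are joined to the dialdehyde; the two esters are reduced.
- Stereochemistry: C2 (R in the target) is set once, by the chiral imidazolidinone in the cycloaddition, and the same fragment serves both halves. The side-chain E alkene comes from the stabilised ylide; the polyene geometry comes from the all-E dialdehyde and thermal equilibration.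

Key step: step 5

Assumption: the facial bias of the imidazolidinone catalyst known for acrolein with simple acyclic dienes is taken to hold for diene 7 (the enantiomeric catalyst would serve if the sense proved opposite), and the all-E C20 dialdehyde 17 is taken as a purchased carotenoid building block.

**Route**

Step 1
Reactants: 1 ethyl 3-methylbut-2-enoate
Product: 3 ethyl 2-bromo-3-methylbut-2-enoate, via vicinal dibromide 2 (not isolated)
Conditions: Br2, CH2Cl2, 0 °C; then Et3N, 0 °C to reflux
Reagents that add atoms: bromine, BrBr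
Why: Bromination–dehydrobromination (addition of Br2, then E2 loss of HBr through the acidic α-hydrogen) should give the α-bromo enoate, which has no alkene geometry to control because the β-carbon bears two methyl groups.

Step 2
Reactants: 3 ethyl 2-bromo-3-methylbut-2-enoate; 4 isopropenylboronic acid pinacol ester
Product: 5 ethyl 3-methyl-2-(prop-1-en-2-yl)but-2-enoate
Conditions: Pd(dppf)Cl2 (5 mol %), K2CO3, 1,4-dioxane/H2O, 80 °C
Reagents that add atoms: none
Why: Suzuki–Miyaura coupling of an α-bromo acrylate (fast oxidative addition) with an alkenylboronate should forge the tetrasubstituted alkene of the cross-conjugated dienoate, with no stereocentre or alkene geometry at stake.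

Step 3
Reactants: 5 ethyl 3-methyl-2-(prop-1-en-2-yl)but-2-enoate
Product: 6 3-methyl-2-(prop-1-en-2-yl)but-2-en-1-ol
Conditions: i-Bu2AlH (2.2 equiv), CH2Cl2, −78 to 0 °C; aq. potassium sodium tartrate
Reagents that add atoms: none
Why: 1,2-Reduction of the conjugated ester by two hydride equivalents (i-Bu2AlH ester reduction) should give the allylic alcohol without touching the diene.

Step 4
Reactants: 6 3-methyl-2-(prop-1-en-2-yl)but-2-en-1-ol
Product: 7 tert-butyl{[3-methyl-2-(prop-1-en-2-yl)but-2-en-1-yl]oxy}diphenylsilane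
Conditions: t-BuPh2SiCl, imidazole, CH2Cl2, rt
Reagents that add atoms: tert-butyl(chloro)diphenylsilane, CC(C)(C)[Si](Cl)(c1ccccc1)c1ccccc1
Why: Imidazole-promoted silylation installs a TBDPS ether that should tolerate the amine salt of step 5, the ylide of step 6 and the aqueous acid of step 7, and it removes a free hydroxyl that could add to the iminium ion.

Step 5
Reactants: 7 tert-butyl{[3-methyl-2-(prop-1-en-2-yl)but-2-en-1-yl]oxy}diphenylsilane; 8 acrolein (3 equiv)
Product: 11 (1S)-3-{[tert-butyl(diphenyl)silyl]oxymethyl}-2,2,4-trimethylcyclohex-3-ene-1-carbaldehyde, via acrolein iminium chloride 9 (not isolated), via cycloadduct iminium chloride 10 (not isolated)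
Conditions: (5R)-5-benzyl-2,2,3-trimethylimidazolidin-4-one hydrochloride (20 mol %), CH3NO2/H2O 95:5, 0 °C to rt
Reagents that add atoms: water, O
Why: Proposed new method: the amine salt condenses with acrolein (with loss of water) to the E-configured iminium ion 9, whose β-carbon is attacked by the unsubstituted CH2 terminus of diene 7 in a concerted but strongly asynchronous [4+2] (in the limit a Michael addition leaving a 1,1,3-trialkylallyl cation that the enamine α-carbon closes at the dimethyl-bearing terminus), and hydrolysis of iminium 10 by the water of the medium restores the carbonyl oxygen, frees aldehyde 11 and returns the amine hydrochloride to the cycle. The closest known reaction type is the imidazolidinone-catalysed enantioselective Diels–Alder reaction of acrolein with simple acyclic dienes such as isoprene, together with Lewis-acid-promoted cycloadditions of 2,4-dimethylpenta-1,3-diene with acrylic dienophiles; new here is a diene whose reacting terminus is fully substituted and becomes a quaternary carbon. The six-membered carbocycle is closed intermolecularly in the [π4s+π2s] mode (6-endo-trig onto the allyl cation in the stepwise limit), and the ring double bond is born tetrasubstituted between the methyl-bearing and the CH2OSi-bearing carbons. The only new stereocentre, the former α-carbon of acrolein, is set by the catalyst: the benzyl group of the (5R)-imidazolidinone shields one π-face of the s-trans E-iminium ion, so the diene should add to the Re face of the α-carbon and the carbaldehyde-bearing carbon becomes S (R in the target once the priorities change). The step needs ortho regioselectivity and cycloaddition in preference to acrolein oligomerisation; the two methyl groups on the diene terminus polarise the diene so that its CH2 end bonds to the β-carbon, and the substituents on both inner carbons disfavour the s-trans conformer so that a cisoid geometry is within reach.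

Step 6
Reactants: 11 (1S)-3-{[tert-butyl(diphenyl)silyl]oxymethyl}-2,2,4-trimethylcyclohex-3-ene-1-carbaldehyde
Product: 12 tert-butyl{[(5R)-5-(2-methoxyethenyl)-2,6,6-trimethylcyclohex-1-en-1-yl]methoxy}diphenylsilane (E/Z mixture)
Conditions: MeOCH2PPh3Cl (1.5 equiv), KN(SiMe3)2 (1.4 equiv), THF, 0 °C; then 11, −78 to 0 °C
Reagents that add atoms: (methoxymethyl)triphenylphosphonium chloride, COC[P+](c1ccccc1)(c1ccccc1)c1ccccc1.[Cl-]
Why: Wittig olefination with the non-stabilised methoxymethylene ylide, preformed with a slight deficit of base and used cold, should give the enol ether (either geometry serves) before the α-stereocentre can enolise; the descriptor changes from S to R through the priority rules only.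

Step 7
Reactants: 12 tert-butyl{[(5R)-5-(2-methoxyethenyl)-2,6,6-trimethylcyclohex-1-en-1-yl]methoxy}diphenylsilane
Product: 13 2-[(1R)-3-{[tert-butyl(diphenyl)silyl]oxymethyl}-2,2,4-trimethylcyclohex-3-en-1-yl]acetaldehyde
Conditions: 1 M aq. HCl, THF, 0 °C to rt
Reagents that add atoms: water, O
Why: Acid-catalysed enol ether hydrolysis (C-protonation, hemiacetal, loss of methanol) completes the one-carbon homologation, after which the stereocentre is β to the carbonyl and configurationally safe; the TBDPS ether should tolerate dilute acid.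

Step 8
Reactants: 13 2-[(1R)-3-{[tert-butyl(diphenyl)silyl]oxymethyl}-2,2,4-trimethylcyclohex-3-en-1-yl]acetaldehyde
Product: 14 ethyl (2E)-4-[(1R)-3-{[tert-butyl(diphenyl)silyl]oxymethyl}-2,2,4-trimethylcyclohex-3-en-1-yl]-2-methylbut-2-enoate
Conditions: Ph3P=C(CH3)CO2Et (1.3 equiv), CH2Cl2, rt
Reagents that add atoms: ethyl 2-(triphenylphosphoranylidene)propanoate, CCOC(=O)C(C)=P(c1ccccc1)(c1ccccc1)c1ccccc1
Why: Wittig reaction with a stabilised ylide should give the E trisubstituted enoate through reversible, thermodynamically controlled oxaphosphetane formation, and it keeps the side-chain oxygen masked as an ester that survives the acidic step 10.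

Step 9
Reactants: 14 ethyl (2E)-4-[(1R)-3-{[tert-butyl(diphenyl)silyl]oxymethyl}-2,2,4-trimethylcyclohex-3-en-1-yl]-2-methylbut-2-enoate
Product: 15 ethyl (2E)-4-[(1R)-3-(hydroxymethyl)-2,2,4-trimethylcyclohex-3-en-1-yl]-2-methylbut-2-enoate
Conditions: Bu4NF, AcOH (1:1), THF, 0 °C to rt
Reagents that add atoms: none
Why: Fluoride-mediated desilylation, buffered with acetic acid so that the enoate is neither hydrolysed nor deconjugated, should free the hindered allylic alcohol.

Step 10
Reactants: 15 ethyl (2E)-4-[(1R)-3-(hydroxymethyl)-2,2,4-trimethylcyclohex-3-en-1-yl]-2-methylbut-2-enoate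
Product: 16 ({(5R)-5-[(2E)-4-ethoxy-3-methyl-4-oxobut-2-en-1-yl]-2,6,6-trimethylcyclohex-1-en-1-yl}methyl)triphenylphosphonium bromide
Conditions: Ph3P·HBr, CH2Cl2, rt
Reagents that add atoms: triphenylphosphine hydrobromide, [PH+](c1ccccc1)(c1ccccc1)c1ccccc1.[Br-]
Why: SN1-type allylic substitution, in which the acidic phosphonium salt ionises the allylic alcohol to the ring-stabilised allyl cation and PPh3 captures it at the unhindered primary carbon (the standard preparation of cyclogeranyl-type Wittig salts), should give the phosphonium bromide without touching the ester or the remote stereocentre.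

Step 11
Reactants: 16 ({(5R)-5-[(2E)-4-ethoxy-3-methyl-4-oxobut-2-en-1-yl]-2,6,6-trimethylcyclohex-1-en-1-yl}methyl)triphenylphosphonium bromide (2.2 equiv); 17 crocetindialdehyde (1.0 equiv)
Product: 20 (2R,2'R)-2,2'-bis[(2E)-3-(ethoxycarbonyl)but-2-en-1-yl]-β,β-carotene, via phosphorus ylide 18 (not isolated), via mono-olefination aldehyde 19 (not isolated)
Conditions: NaN(SiMe3)2 (2.2 equiv), THF, −78 °C; then 17, −78 °C to rt; then heptane, reflux
Reagents that add atoms: none
Why: Two-directional Wittig olefination: the allylic ylide 18 adds to one formyl group of the symmetrical C20 dialdehyde to give 19 and then to the second, and heating should equilibrate the crowded Z isomers at the new C7=C8 bonds to the all-E polyene, as is usual for carotenoids.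

Step 12
Reactants: 20 (2R,2'R)-2,2'-bis[(2E)-3-(ethoxycarbonyl)but-2-en-1-yl]-β,β-carotene
Product: 21 (2R,2'R)-2,2'-bis[(2E)-4-hydroxy-3-methylbut-2-en-1-yl]-β,β-carotene
Conditions: i-Bu2AlH (6 equiv), CH2Cl2/THF, −78 to −30 °C; aq. potassium sodium tartrate
Reagents that add atoms: none
Why: i-Bu2AlH reduction of both isolated enoate esters should give the two primary allylic alcohols without reducing or isomerising the polyene and leaves both R stereocentres untouched.

**Compound list**

1 | ethyl 3-methylbut-2-enoate | CCOC(=O)C=C(C)C | starting material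
2 | ethyl 2,3-dibromo-3-methylbutanoate (racemic) | CCOC(=O)C(Br)C(C)(C)Br | intermediate
3 | ethyl 2-bromo-3-methylbut-2-enoate | CCOC(=O)C(Br)=C(C)C | intermediate
4 | isopropenylboronic acid pinacol ester (4,4,5,5-tetramethyl-2-(prop-1-en-2-yl)-1,3,2-dioxaborolane) | CC(=C)B1OC(C)(C)C(C)(C)O1 | starting material
5 | ethyl 3-methyl-2-(prop-1-en-2-yl)but-2-enoate | CCOC(=O)C(C(C)=C)=C(C)C | intermediate
6 | 3-methyl-2-(prop-1-en-2-yl)but-2-en-1-ol | CC(C)=C(CO)C(C)=C | intermediate
7 | tert-butyl{[3-methyl-2-(prop-1-en-2-yl)but-2-en-1-yl]oxy}diphenylsilane | CC(C)=C(CO[Si](c1ccccc1)(c1ccccc1)C(C)(C)C)C(C)=C | intermediate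
8 | acrolein (prop-2-enal) | C=CC=O | starting material
9 | (5R)-5-benzyl-2,2,3-trimethyl-4-oxo-1-[(E)-prop-2-en-1-ylidene]imidazolidin-1-ium chloride | C=C/C=[N+]1\[C@H](Cc2ccccc2)C(=O)N(C)C1(C)C.[Cl-] | intermediate
10 | (5R)-5-benzyl-1-{(E)-[(1S)-3-{[tert-butyl(diphenyl)silyl]oxymethyl}-2,2,4-trimethylcyclohex-3-en-1-yl]methylidene}-2,2,3-trimethyl-4-oxoimidazolidin-1-ium chloride | CC1=C(CO[Si](c2ccccc2)(c2ccccc2)C(C)(C)C)C(C)(C)[C@H](CC1)/C=[N+]1\[C@H](Cc2ccccc2)C(=O)N(C)C1(C)C.[Cl-] | intermediate
11 | (1S)-3-{[tert-butyl(diphenyl)silyl]oxymethyl}-2,2,4-trimethylcyclohex-3-ene-1-carbaldehyde | O=C[C@H]1CCC(C)=C(CO[Si](c2ccccc2)(c2ccccc2)C(C)(C)C)C1(C)C | intermediate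
12 | tert-butyl{[(5R)-5-(2-methoxyethenyl)-2,6,6-trimethylcyclohex-1-en-1-yl]methoxy}diphenylsilane (E/Z mixture) | COC=C[C@H]1CCC(C)=C(CO[Si](c2ccccc2)(c2ccccc2)C(C)(C)C)C1(C)C | intermediate
13 | 2-[(1R)-3-{[tert-butyl(diphenyl)silyl]oxymethyl}-2,2,4-trimethylcyclohex-3-en-1-yl]acetaldehyde | O=CC[C@H]1CCC(C)=C(CO[Si](c2ccccc2)(c2ccccc2)C(C)(C)C)C1(C)C | intermediate
14 | ethyl (2E)-4-[(1R)-3-{[tert-butyl(diphenyl)silyl]oxymethyl}-2,2,4-trimethylcyclohex-3-en-1-yl]-2-methylbut-2-enoate | CCOC(=O)/C(C)=C/C[C@H]1CCC(C)=C(CO[Si](c2ccccc2)(c2ccccc2)C(C)(C)C)C1(C)C | intermediate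
15 | ethyl (2E)-4-[(1R)-3-(hydroxymethyl)-2,2,4-trimethylcyclohex-3-en-1-yl]-2-methylbut-2-enoate | CCOC(=O)/C(C)=C/C[C@H]1CCC(C)=C(CO)C1(C)C | intermediate
16 | ({(5R)-5-[(2E)-4-ethoxy-3-methyl-4-oxobut-2-en-1-yl]-2,6,6-trimethylcyclohex-1-en-1-yl}methyl)triphenylphosphonium bromide | CCOC(=O)/C(C)=C/C[C@H]1CCC(C)=C(C[P+](c2ccccc2)(c2ccccc2)c2ccccc2)C1(C)C.[Br-] | intermediate
17 | crocetindialdehyde, (2E,4E,6E,8E,10E,12E,14E)-2,6,11,15-tetramethylhexadeca-2,4,6,8,10,12,14-heptaenedial | O=C/C(C)=C/C=C/C(C)=C/C=C/C=C(C)/C=C/C=C(C)/C=O | starting material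
18 | ethyl (2E)-2-methyl-4-{(1R)-2,2,4-trimethyl-3-[(triphenylphosphoranylidene)methyl]cyclohex-3-en-1-yl}but-2-enoate | CCOC(=O)/C(C)=C/C[C@H]1CCC(C)=C(C=P(c2ccccc2)(c2ccccc2)c2ccccc2)C1(C)C | intermediate
19 | (2R)-2-[(2E)-3-(ethoxycarbonyl)but-2-en-1-yl]-8'-apo-β-caroten-8'-al (7E isomer shown) | CCOC(=O)/C(C)=C/C[C@H]1CCC(C)=C(/C=C/C(C)=C/C=C/C(C)=C/C=C/C=C(C)/C=C/C=C(C)/C=O)C1(C)C | intermediate
20 | (2R,2'R)-2,2'-bis[(2E)-3-(ethoxycarbonyl)but-2-en-1-yl]-β,β-carotene | CC1=C(/C=C/C(C)=C/C=C/C(C)=C/C=C/C=C(C)/C=C/C=C(C)/C=C/C2=C(C)CC[C@H](C/C=C(\C)C(=O)OCC)C2(C)C)C(C)(C)[C@@H](C/C=C(\C)C(=O)OCC)CC1 | intermediate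
21 | (2R,2'R)-2,2'-bis[(2E)-4-hydroxy-3-methylbut-2-en-1-yl]-β,β-carotene | CC1=C(/C=C/C(C)=C/C=C/C(C)=C/C=C/C=C(C)/C=C/C=C(C)/C=C/C2=C(C)CC[C@H](C/C=C(\C)CO)C2(C)C)C(C)(C)[C@@H](C/C=C(\C)CO)CC1 | target

**Count**

Total steps: 12. Longest linear sequence: 12 steps (1 to 21); compounds 4, 8 and 17 are purchased, and the one ring fragment 16 is used twice in step 11.

**Steps most likely to fail**

1. Step 5 (bears the label). The twisted, fully substituted diene may add too slowly to the iminium ion, so that acrolein oligomerisation or acid-induced decomposition of the diene wins, and facial selectivity may erode if bond formation becomes fully stepwise. The fallback uses known chemistry, an auxiliary-controlled cycloaddition with a chelating aluminium Lewis acid; it sets out from diene 7 and returns at aldehyde 11. Commercial (4R)-4-benzyl-1,3-oxazolidin-2-one is N-acylated (n-BuLi, acryloyl chloride, THF, −78 °C) to (4R)-3-acryloyl-4-benzyl-1,3-oxazolidin-2-one F1. F1 and 7 with Et2AlCl (1.4 equiv, CH2Cl2, −78 to −20 °C) should give the imide adduct (4R)-4-benzyl-3-{[(1S)-3-{[tert-butyl(diphenyl)silyl]oxymethyl}-2,2,4-trimethylcyclohex-3-en-1-yl]carbonyl}-1,3-oxazolidin-2-one F2. The benzyl group shields the α-Si face of the chelated s-cis acrylimide, so the diene should add to the α-Re face, as the target requires. LiBH4 (THF, MeOH, 0 °C) should remove the auxiliary reductively to give [(1S)-3-{[tert-butyl(diphenyl)silyl]oxymethyl}-2,2,4-trimethylcyclohex-3-en-1-yl]methanol F3, and Swern oxidation ((COCl)2, DMSO, Et3N, −78 °C) returns aldehyde 11.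

2. Step 11. The bulky triphenylphosphonium ylide sits on a carbon flanked by the gem-dimethyl and the methyl-bearing ring carbons, so its addition may be sluggish, the second olefination incomplete and the Z to E equilibration imperfect. The fallback replaces the phosphorus ylide by a smaller sulfonyl carbanion (Julia–Kocienski olefination); it sets out from alcohol 15 and returns at diester 20. Mitsunobu reaction of 15 (1-phenyl-1H-tetrazole-5-thiol, PPh3, diisopropyl azodicarboxylate, THF, 0 °C) should give ethyl (2E)-2-methyl-4-[(1R)-2,2,4-trimethyl-3-{[(1-phenyl-1H-tetrazol-5-yl)sulfanyl]methyl}cyclohex-3-en-1-yl]but-2-enoate F4. Oxidation ((NH4)6Mo7O24·4H2O cat., H2O2, EtOH, 0 °C to rt) should give ethyl (2E)-2-methyl-4-[(1R)-2,2,4-trimethyl-3-{[(1-phenyl-1H-tetrazol-5-yl)sulfonyl]methyl}cyclohex-3-en-1-yl]but-2-enoate F5. Deprotonation of F5 (2.2 equiv, KN(SiMe3)2, THF, −78 °C) and addition of dialdehyde 17, followed by the same thermal equilibration, should give 20.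

3. Step 6. The basic ylide may enolise the aldehyde, which would erode the only stereocentre, and olefination next to the quaternary carbon may be slow. The fallback avoids base on the enolisable aldehyde (Corey–Fuchs homologation, then anti-Markovnikov alkyne hydroboration); it sets out from aldehyde 11 and returns at aldehyde 13. CBr4 and PPh3 (CH2Cl2, 0 °C) should give tert-butyl{[(5R)-5-(2,2-dibromoethenyl)-2,6,6-trimethylcyclohex-1-en-1-yl]methoxy}diphenylsilane F6. n-BuLi (2.1 equiv, THF, −78 °C, then water) should give tert-butyl{[(5R)-5-ethynyl-2,6,6-trimethylcyclohex-1-en-1-yl]methoxy}diphenylsilane F7. Dicyclohexylborane (THF, 0 °C) followed by NaBO3·4H2O should hydrate the terminal alkyne in the anti-Markovnikov sense to aldehyde 13, leaving the tetrasubstituted ring alkene alone.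

**Further compounds**

F1 | step 5 | (4R)-3-acryloyl-4-benzyl-1,3-oxazolidin-2-one | C=CC(=O)N1[C@H](Cc2ccccc2)COC1=O
F2 | step 5 | (4R)-4-benzyl-3-{[(1S)-3-{[tert-butyl(diphenyl)silyl]oxymethyl}-2,2,4-trimethylcyclohex-3-en-1-yl]carbonyl}-1,3-oxazolidin-2-one | O=C([C@H]1CCC(C)=C(CO[Si](c2ccccc2)(c2ccccc2)C(C)(C)C)C1(C)C)N1[C@H](Cc2ccccc2)COC1=O
F3 | step 5 | [(1S)-3-{[tert-butyl(diphenyl)silyl]oxymethyl}-2,2,4-trimethylcyclohex-3-en-1-yl]methanol | OC[C@H]1CCC(C)=C(CO[Si](c2ccccc2)(c2ccccc2)C(C)(C)C)C1(C)C
F4 | step 11 | ethyl (2E)-2-methyl-4-[(1R)-2,2,4-trimethyl-3-{[(1-phenyl-1H-tetrazol-5-yl)sulfanyl]methyl}cyclohex-3-en-1-yl]but-2-enoate | CCOC(=O)/C(C)=C/C[C@H]1CCC(C)=C(CSc2nnnn2-c2ccccc2)C1(C)C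
F5 | step 11 | ethyl (2E)-2-methyl-4-[(1R)-2,2,4-trimethyl-3-{[(1-phenyl-1H-tetrazol-5-yl)sulfonyl]methyl}cyclohex-3-en-1-yl]but-2-enoate | CCOC(=O)/C(C)=C/C[C@H]1CCC(C)=C(CS(=O)(=O)c2nnnn2-c2ccccc2)C1(C)C
F6 | step 6 | tert-butyl{[(5R)-5-(2,2-dibromoethenyl)-2,6,6-trimethylcyclohex-1-en-1-yl]methoxy}diphenylsilane | BrC(Br)=C[C@H]1CCC(C)=C(CO[Si](c2ccccc2)(c2ccccc2)C(C)(C)C)C1(C)C
F7 | step 6 | tert-butyl{[(5R)-5-ethynyl-2,6,6-trimethylcyclohex-1-en-1-yl]methoxy}diphenylsilane | C#C[C@H]1CCC(C)=C(CO[Si](c2ccccc2)(c2ccccc2)C(C)(C)C)C1(C)C
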